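**Plan**
Retrosynthesis: the side-chain acetate, the 2-O-methyl group and benzyl masks on the acid and the 4-OH are removed first, and the arene is read as a dehydrogenated 2,4-dioxocyclohexane-1-carboxylate.
Enabling feature: the benzene ring carries the carboxyl on C1, oxygen on C2 and C4 and the alkyl chain on C6, so cutting C1–C6 and C3–C4 leaves an acetoacetate (C1–C3 plus carboxyl) and a 2-enoate (C4–C6 plus chain).
The enoate is cut at its C=C bond (cross-metathesis with an acrylate) and the homoallylic carbinol at the two C–C bonds beside it, back to a three-carbon epoxide and two Grignard reagents.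
Forward: the chain is built first (steps 1–4); the only ring closes in step 5, Michael bond C1–C6 first and Claisen bond C3–C4 second, and is aromatised in step 6.
Steps 7–11 differentiate the phenols (4-O-benzyl, 2-O-methyl), exchange the silyl ether for the acetate and free the acid and the 4-OH together by hydrogenolysis.
Stereochemistry: the single stereocentre is C2 of commercial (R)-epichlorohydrin; no bond to it is made or broken in any step, so it arrives unchanged as the (R)-acetoxy carbon.

Key step: step 5

Remark: ring positions are numbered C1 (carboxyl-bearing), C2 (methoxy), C4 (hydroxy) and C6 (chain) throughout; dione 12 is carried on as its mixture of ring diastereomers and keto–enol tautomers, which all converge in step 6.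

Step 1
Reactants: 1 (R)-epichlorohydrin [(R)-2-(chloromethyl)oxirane]; 2 decylmagnesium bromide
Product: 4 (R)-2-undecyloxirane, via (R)-1-chlorotridecan-2-ol 3 (not isolated)
Conditions: 2 (1.2 equiv), CuI (5 mol%), THF, −40 → −20 °C; then MeOH and aq NaOH (2 M), 20 °C
Reagents that add atoms: none
Why: Copper-catalysed Grignard opening of the epoxide at its CH2 carbon followed by Williamson-type closure of the chlorohydrin alkoxide is a standard way from epichlorohydrin to terminal epoxides, and because only the two CH2 carbons react the (R) centre is transferred intact.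

Step 2
Reactants: 4 (R)-2-undecyloxirane; 5 vinylmagnesium bromide
Product: 6 (R)-pentadec-1-en-4-ol
Conditions: 5 (1.5 equiv), CuI (10 mol%), THF, −40 → 0 °C; then aq NH4Cl
Reagents that add atoms: none
Why: Copper-catalysed SN2 opening of a monosubstituted epoxide by a vinyl Grignard reagent takes place at the unhindered CH2 carbon, so the homoallylic alcohol should form with the carbinol configuration untouched.

Step 3
Reactants: 6 (R)-pentadec-1-en-4-ol
Product: 7 (R)-tert-butyldimethyl(pentadec-1-en-4-yloxy)silane
Conditions: TBSCl (1.2 equiv), imidazole (2.5 equiv), DMF, 20 °C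
Reagents that add atoms: tert-butyldimethylsilyl chloride, CC(C)(C)[Si](C)(C)Cl
Why: Imidazole-promoted silylation of a secondary alcohol gives a silyl ether that should tolerate the alkoxide base, the quinone oxidant and the carbonate alkylations of steps 5–8.

Step 4
Reactants: 7 (R)-tert-butyldimethyl(pentadec-1-en-4-yloxy)silane; 8 benzyl acrylate
Product: 9 benzyl (R,E)-5-(tert-butyldimethylsilyloxy)hexadec-2-enoate
Conditions: 8 (3 equiv), second-generation Grubbs catalyst RuCl2(=CHPh)(PCy3)(H2IMes) (3 mol%), CH2Cl2, 40 °C
Reagents that add atoms: none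
Why: Olefin cross-metathesis of an unhindered terminal alkene with an excess of an acrylate is a reliable, E-selective pairing driven by loss of ethene.

Step 5
Reactants: 9 benzyl (R,E)-5-(tert-butyldimethylsilyloxy)hexadec-2-enoate; 10 benzyl acetoacetate
Product: 12 benzyl 6-[(R)-2-(tert-butyldimethylsilyloxy)tridecyl]-2,4-dioxocyclohexane-1-carboxylate, via Michael adduct 11 (not isolated)
Conditions: 10 (1.3 equiv), KOt-Bu (1.1 equiv), t-BuOH/THF, 20 → 70 °C; then 1 M HCl, 0 °C
Reagents that add atoms: none
Why: Deprotonation of 10 at its doubly activated CH2 (future C1) gives a stabilised potassium enolate that adds to the β-carbon of 9 (future C6) and forms the C1–C6 bond of adduct 11. Proton exchange through t-BuOH then makes the less stable enolate at the acetyl CH3 (C3) available, and this carbon attacks the carbonyl of the enoate-derived benzyl ester (C4), expels benzyloxide and forms the C3–C4 bond. The closest known reaction is the Michael–Claisen (Michael–Dieckmann) condensation of acetoacetates with 2-enoates to dihydroorsellinates. The carbocycle closes in the 6-exo-trig mode by acyl substitution; the only other carbon nucleophile of 11 could close a four-membered ring at best. The new ring stereocentres C1 and C6 are not controlled and need not be, since C1 equilibrates under the conditions and both are erased in step 6, while the silyloxy-bearing centre lies outside the reacting atoms and is unaffected. The step needs regioselectivity only (central carbon as Michael donor, methyl carbon as the carbon that is acylated), which follows from the acidity order within 10 and from the final deprotonation of 12 to its vinylogous-acid enolate; keeping KOt-Bu below the amount of 10 leaves no free alkoxide beside 9 and should suppress γ-deprotonation and loss of the δ-silyloxy group, and matched benzyl esters make any ester exchange degenerate.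

Step 6
Reactants: 12 benzyl 6-[(R)-2-(tert-butyldimethylsilyloxy)tridecyl]-2,4-dioxocyclohexane-1-carboxylate
Product: 13 benzyl 2,4-dihydroxy-6-[(R)-2-(tert-butyldimethylsilyloxy)tridecyl]benzoate
Conditions: DDQ (1.2 equiv), 1,4-dioxane, 90 °C
Reagents that add atoms: none
Why: Quinone dehydrogenation, in which DDQ abstracts hydride from the enolised cyclohexane-1,3-dione and proton loss and tautomerisation give the aromatic resorcylate, runs under neutral conditions that the silyl ether and the benzyl ester should tolerate.

Step 7
Reactants: 13 benzyl 2,4-dihydroxy-6-[(R)-2-(tert-butyldimethylsilyloxy)tridecyl]benzoate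
Product: 14 benzyl 4-(benzyloxy)-2-hydroxy-6-[(R)-2-(tert-butyldimethylsilyloxy)tridecyl]benzoate
Conditions: BnBr (1.05 equiv), K2CO3 (1.5 equiv), acetone, 50 °C
Reagents that add atoms: benzyl bromide, BrCc1ccccc1
Why: Williamson etherification with a weak base is selective for the 4-OH, because the 2-OH is held in a hydrogen bond to the ester carbonyl and is both less acidic and less nucleophilic.

Step 8
Reactants: 14 benzyl 4-(benzyloxy)-2-hydroxy-6-[(R)-2-(tert-butyldimethylsilyloxy)tridecyl]benzoate
Product: 15 benzyl 4-(benzyloxy)-2-methoxy-6-[(R)-2-(tert-butyldimethylsilyloxy)tridecyl]benzoate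
Conditions: MeI (5 equiv), K2CO3 (3 equiv), DMF, 40 °C
Reagents that add atoms: iodomethane, CI
Why: Williamson methylation of the remaining hydrogen-bonded phenol needs only excess MeI in warm DMF, conditions under which the silyl ether, the benzyl ether and the benzyl ester are inert.

Step 9
Reactants: 15 benzyl 4-(benzyloxy)-2-methoxy-6-[(R)-2-(tert-butyldimethylsilyloxy)tridecyl]benzoate
Product: 16 benzyl 4-(benzyloxy)-6-[(R)-2-hydroxytridecyl]-2-methoxybenzoate
Conditions: HF·pyridine, pyridine/THF, 0 → 20 °C
Reagents that add atoms: none
Why: Fluoride cleavage of the Si–O bond with pyridine-buffered HF frees the alcohol without generating an alkoxide, which should hold back lactonisation onto the hindered 2,6-disubstituted benzyl ester, and the C–O bond at the stereocentre is not touched.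

Step 10
Reactants: 16 benzyl 4-(benzyloxy)-6-[(R)-2-hydroxytridecyl]-2-methoxybenzoate
Product: 17 benzyl 6-[(R)-2-acetoxytridecyl]-4-(benzyloxy)-2-methoxybenzoate
Conditions: Ac2O (2 equiv), pyridine, DMAP (5 mol%), CH2Cl2, 0 °C, on freshly prepared crude 16
Reagents that add atoms: acetic anhydride, CC(=O)OC(C)=O
Why: DMAP-catalysed acylation of the secondary alcohol is fast at 0 °C and should outrun lactonisation, and it retains configuration because only the O–H bond reacts.

Step 11
Reactants: 17 benzyl 6-[(R)-2-acetoxytridecyl]-4-(benzyloxy)-2-methoxybenzoate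
Product: 18 6-[(R)-2-acetoxytridecyl]-4-hydroxy-2-methoxybenzoic acid (CNP0255988.1)
Conditions: H2 (1 atm), 10% Pd/C, EtOAc, 20 °C
Reagents that add atoms: none
Why: Catalytic hydrogenolysis over Pd/C cleaves both benzylic C–O bonds (ester and aryl ether) under neutral conditions that spare the aliphatic acetate and the methyl ether and avoid the acid or heat that could decarboxylate the electron-rich benzoic acid.

**Compound list**
1 | (R)-epichlorohydrin, (R)-2-(chloromethyl)oxirane | ClC[C@H]1CO1 | starting material
2 | decylmagnesium bromide | CCCCCCCCCC[Mg]Br | starting material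
3 | (R)-1-chlorotridecan-2-ol (present as its magnesium alkoxide) | CCCCCCCCCCC[C@H](CCl)O | intermediate
4 | (R)-2-undecyloxirane | CCCCCCCCCCC[C@@H]1CO1 | intermediate
5 | vinylmagnesium bromide | C=C[Mg]Br | starting material
6 | (R)-pentadec-1-en-4-ol | CCCCCCCCCCC[C@H](CC=C)O | intermediate
7 | (R)-tert-butyldimethyl(pentadec-1-en-4-yloxy)silane | CCCCCCCCCCC[C@H](CC=C)O[Si](C)(C)C(C)(C)C | intermediate
8 | benzyl acrylate | C=CC(=O)OCc1ccccc1 | starting material
9 | benzyl (R,E)-5-(tert-butyldimethylsilyloxy)hexadec-2-enoate | CCCCCCCCCCC[C@H](C/C=C/C(=O)OCc1ccccc1)O[Si](C)(C)C(C)(C)C | intermediate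
10 | benzyl acetoacetate | CC(=O)CC(=O)OCc1ccccc1 | starting material
11 | dibenzyl 2-acetyl-3-[(R)-2-(tert-butyldimethylsilyloxy)tridecyl]pentanedioate (Michael adduct, mixture at the two new centres) | CCCCCCCCCCC[C@H](CC(CC(=O)OCc1ccccc1)C(C(C)=O)C(=O)OCc1ccccc1)O[Si](C)(C)C(C)(C)C | intermediate
12 | benzyl 6-[(R)-2-(tert-butyldimethylsilyloxy)tridecyl]-2,4-dioxocyclohexane-1-carboxylate (ring diastereomers and enol tautomers) | CCCCCCCCCCC[C@H](CC1CC(=O)CC(=O)C1C(=O)OCc1ccccc1)O[Si](C)(C)C(C)(C)C | intermediate
13 | benzyl 2,4-dihydroxy-6-[(R)-2-(tert-butyldimethylsilyloxy)tridecyl]benzoate | CCCCCCCCCCC[C@H](Cc1cc(O)cc(O)c1C(=O)OCc1ccccc1)O[Si](C)(C)C(C)(C)C | intermediate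
14 | benzyl 4-(benzyloxy)-2-hydroxy-6-[(R)-2-(tert-butyldimethylsilyloxy)tridecyl]benzoate | CCCCCCCCCCC[C@H](Cc1cc(OCc2ccccc2)cc(O)c1C(=O)OCc1ccccc1)O[Si](C)(C)C(C)(C)C | intermediate
15 | benzyl 4-(benzyloxy)-2-methoxy-6-[(R)-2-(tert-butyldimethylsilyloxy)tridecyl]benzoate | CCCCCCCCCCC[C@H](Cc1cc(OCc2ccccc2)cc(OC)c1C(=O)OCc1ccccc1)O[Si](C)(C)C(C)(C)C | intermediate
16 | benzyl 4-(benzyloxy)-6-[(R)-2-hydroxytridecyl]-2-methoxybenzoate | CCCCCCCCCCC[C@H](Cc1cc(OCc2ccccc2)cc(OC)c1C(=O)OCc1ccccc1)O | intermediate
17 | benzyl 6-[(R)-2-acetoxytridecyl]-4-(benzyloxy)-2-methoxybenzoate | CCCCCCCCCCC[C@H](Cc1cc(OCc2ccccc2)cc(OC)c1C(=O)OCc1ccccc1)OC(C)=O | intermediate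
18 | 6-[(R)-2-acetoxytridecyl]-4-hydroxy-2-methoxybenzoic acid | CCCCCCCCCCC[C@H](Cc1cc(O)cc(OC)c1C(=O)O)OC(C)=O | target

**Step count**
Total: 11 steps. Longest linear sequence: 11 steps (1 → 18); compounds 2, 5, 8 and 10 enter as purchased materials.

**Steps most likely to fail**

Step 5. Two processes threaten it: γ-deprotonation of the enoate followed by β-elimination of the silyloxy group before the conjugate addition is complete, and stalling at the open-chain adduct because the ring-closing acylation is slow. The fallback sets out from 7 and returns at 12 by exchanging the donor and acceptor roles. Cross-metathesis of 7 with methyl vinyl ketone (second-generation Grubbs catalyst, CH2Cl2, 40 °C) should give the enone (R,E)-6-(tert-butyldimethylsilyloxy)heptadec-3-en-2-one F1. Dibenzyl malonate then adds to this far more reactive acceptor under catalytic KOt-Bu at 0 °C to give dibenzyl 2-[(6R)-6-(tert-butyldimethylsilyloxy)-2-oxoheptadecan-4-yl]malonate F2. One equivalent of KOt-Bu in warm t-BuOH/THF closes F2 by Claisen acylation of its methyl ketone enolate on a malonate ester, and acidification gives 12 itself. The Michael bond C1–C6 and the ring are the same, but the ring closes at C2–C3 instead of C3–C4; the enone–malonate pairing is a long-established entry to 5-alkylresorcinol precursors.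

Step 6. Hydride abstraction from the free dione may be sluggish, the enol may add to the quinone instead of being dehydrogenated, or the electron-rich phenol formed may be oxidised further at 90 °C. The fallback sets out from 12 and returns at 13. Silylation with TMSCl/Et3N (MeCN, 20 °C) should give the bis(silyl) dienol ether benzyl 6-[(R)-2-(tert-butyldimethylsilyloxy)tridecyl]-2,4-bis(trimethylsilyloxy)cyclohexa-1,3-diene-1-carboxylate F3 (or a double-bond isomer). As a cyclohexadiene this is expected to be dehydrogenated by DDQ already at 0–20 °C to benzyl 6-[(R)-2-(tert-butyldimethylsilyloxy)tridecyl]-2,4-bis(trimethylsilyloxy)benzoate F4. Dilute aqueous citric acid in THF then hydrolyses the two aryl O–Si bonds while the secondary silyl ether survives, giving 13.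

Step 9. Once the hydroxyl is unmasked it may attack the neighbouring benzyl ester, so that intramolecular transesterification to the six-membered lactone (a 3,4-dihydroisocoumarin) competes with isolation and acetylation. The fallback sets out from 15 and returns at 17 without passing through the free alcohol. Acetolysis of the silyl ether with Ac2O and catalytic Cu(OTf)2 in CH2Cl2 at 0 → 20 °C, a known one-flask silyl ether to acetate exchange, replaces the O–Si bond by O–acetyl directly. This fallback makes no compound outside the list (F0).

**Further compounds**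
F1 | step 5 | (R,E)-6-(tert-butyldimethylsilyloxy)heptadec-3-en-2-one | CCCCCCCCCCC[C@H](C/C=C/C(C)=O)O[Si](C)(C)C(C)(C)C
F2 | step 5 | dibenzyl 2-[(6R)-6-(tert-butyldimethylsilyloxy)-2-oxoheptadecan-4-yl]malonate | CCCCCCCCCCC[C@H](CC(CC(C)=O)C(C(=O)OCc1ccccc1)C(=O)OCc1ccccc1)O[Si](C)(C)C(C)(C)C
F3 | step 6 | benzyl 6-[(R)-2-(tert-butyldimethylsilyloxy)tridecyl]-2,4-bis(trimethylsilyloxy)cyclohexa-1,3-diene-1-carboxylate | CCCCCCCCCCC[C@H](CC1CC(O[Si](C)(C)C)=CC(O[Si](C)(C)C)=C1C(=O)OCc1ccccc1)O[Si](C)(C)C(C)(C)C
F4 | step 6 | benzyl 6-[(R)-2-(tert-butyldimethylsilyloxy)tridecyl]-2,4-bis(trimethylsilyloxy)benzoate | CCCCCCCCCCC[C@H](Cc1cc(O[Si](C)(C)C)cc(O[Si](C)(C)C)c1C(=O)OCc1ccccc1)O[Si](C)(C)C(C)(C)C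
F0 | step 9 | none | none
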